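(The data come from a simulation with made-up constants, noise included.)

- The pitfall in the blue flask is to see 0.800 M of reagent in the second phase, more than the 0.40 M of substrate, and expect a full yield, when its last readings of target lie near 53.0 % with substrate read down to 1.0 %.

| flask | substrate | reagent in the second phase | remark | time | volume of the second phase over the first |
|---|---|---|---|---|---|
| blue | 0.40 M | 0.80 M | the very flask that is asked about, followed so far |  |  |
| amber | 0.40 M | 1.2 M | run made earlier |  |  |
| flask | 0.40 M | 0.800 M |  | 15 h | 1.0 |

| run | time / h | target / % | substrate / % |
|---|---|---|---|
| blue | 0.250 | 16.9 | 50.2 |
| blue | 0.417 | 28.7 | 30.2 |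
| blue | 0.833 | 47.1 | 5.7 |
| blue | 1.50 | 53.0 | 1.9 |
| blue | 3.00 | 52.5 | 1.0 |
| amber | 1.33 | 58.6 | 0 |
| amber | 2.50 | 61.2 | 0 |
| amber | 4.00 | 60.0 | 0 |
| amber | 5.00 | 61.0 | 1.3 |
| amber | 6.00 | 60.9 | 0 |

(standard deviation of a reading: 1 percentage point)

- in percentages every species weighs as the substrate in it: one homo dimer or side product counts as two
- in the second phase: reagent in the second phase; everything else is in the first
- charges count per volume of the first phase; a concentration in a rate is the amount of a species over the volume of its own phase; every rate counts per litre of the first phase
- steps under discussion: reagent in the reaction phase <-> reagent in the second phase; substrate + reagent in the reaction phase -> target; 2 substrate -> homo dimer; substrate <-> dormant form; substrate + target -> side product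
- the earlier runs hold the two phases in the same ratio of volumes as the flask asked about
- what has gone from substrate into another species counts as reacted, even if it can come back

1. amount of target at 15 h, in percent of the substrate charged
2. part of the substrate charged that has reacted at 15 h

- I fold the charges into one number, 0.500, the charge ratio [substrate]/[reagent in the second phase] at the start, which says how much substrate waits on each unit of reagent that has to cross over.
- The last two blue readings give a plateau of 52.8 %, so 0.896 of the charge misses target for each unit that becomes target, the inverse of a selectivity, and I assume this loss is proportional to the ratio, with factor 1.79.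
- To test whether one number is enough, I apply that factor to the amber ratio of 0.333, which gives 62.6 % against a reading of 60.9 % with a scatter of 1 percentage point, so it carries the step between charges but sees nothing after the plateau, and I commit to 52.8 % at 15 h.
- The forecast says 53.5 % and 99.5 %: “I expect about 53%, perhaps slightly more, with conversion essentially complete”.
- The flask gives 57.6 % of target with >99.9 % reacted.

    reagent in the reaction phase ⇌ reagent in the second phase, rate k1*([reagent in the reaction phase] - [reagent in the second phase]/K1) per volume of the first phase (partition coefficient = 0.740, kL = 0.590 h⁻¹)
    substrate + reagent in the reaction phase → target (k = 22.0 M⁻¹ h⁻¹)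
    2 substrate → homo dimer (k = 2.50 M⁻¹ h⁻¹)
    substrate ⇌ dormant form (K = 7.30, k = 0.330 h⁻¹)
    substrate + target → side product (k = 0.200 M⁻¹ h⁻¹)

- My plateau falls 4.8 points short of the flask, but the main reason that the flask misses a full yield is the path from 2 substrate to homo dimer: the same run without that path gives 87.8 % of target against 57.6 %. Recalibrated on this result, the loss per unit of target is 0.735, and scaling it by the ratio to the neighbour with 0.68 M of substrate gives 44.5 %, where that flask holds 43.6 %.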